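**Plan**
Cuts: first the O10–coumaroyl and O1–acyl ester bonds, then C11 goes back to the aldehyde. The whole pyran ring then falls away at C4–C5, C1–C9 and C1–O2, and the remaining cyclopentene is traced through C8–O and C8–C10 to cyclopentenone and formaldehyde.
Enabling feature: C1 and C3 are both aldehyde-level carbons in a 1,5 relationship (C1–C9–C5–C4–C3), attached through the adjacent cis carbons C9 and C5 of the cyclopentane ring. The dihydropyran ring is only the cyclic hemiacetal of this enolised dialdehyde, which is what remains when the cyclobutanol from an enol/alkene [2+2] adduct fragments.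
Forward: the oxygenated cyclopentene ring is built first, the pyran ring is annulated onto C5=C9 photochemically with triformylmethane, and the two acyl groups go on last, with C11 kept as the aldehyde until O10 is esterified.
Stereochemistry: C7 comes from a CBS reduction and C8 from epoxidation anti to O7. C5 and C9 come from cis addition to the alkene face left open by a 7,10-silylene, and C1 from the convex-face and anomeric preference of the lactol. The side-chain centre comes from (S)-3-methylpentanoic acid and the E-alkene from p-coumaric acid.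

Key step: step 7

Convention and assumption: iridoid numbering is used (C1 acetal carbon, O2, C3=C4, ring-fusion carbons C5 and C9, C6–C8 in the cyclopentane, C10 on C8, C11 on C4). β is the face of H5, H9, O7 and C10, and α is the face of 8-OH. Lactol 15 is assumed to interconvert between its C1 epimers and is drawn as the more stable 1β-hydroxy form.

Step 1
Reactants: 1 cyclopent-2-en-1-one; 2 formaldehyde (37% aqueous)
Product: 3 2-(hydroxymethyl)cyclopent-2-en-1-one
Conditions: PBu3 (10 mol %), MeOH/CHCl3, rt
Reagents that add atoms: none
Why: Morita–Baylis–Hillman reaction, well known for cyclopentenone itself: the phosphine adds in conjugate fashion, the enolate takes up formaldehyde at the α-carbon (C8–C10 bond) and loss of phosphine restores the enone, with no stereocentre formed.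

Step 2
Reactants: 3 2-(hydroxymethyl)cyclopent-2-en-1-one
Product: 4 2-[(triethylsilyloxy)methyl]cyclopent-2-en-1-one
Conditions: TESCl, imidazole, CH2Cl2, 0 °C
Reagents that add atoms: chlorotriethylsilane (TESCl), CC[Si](Cl)(CC)CC
Why: Standard silylation of a primary alcohol, which keeps a free OH from binding borane next to the ketone and delivering hydride without the catalyst in step 3.

Step 3
Reactants: 4 2-[(triethylsilyloxy)methyl]cyclopent-2-en-1-one
Product: 6 (1S)-2-(hydroxymethyl)cyclopent-2-en-1-ol, via TES-protected allylic alcohol 5 (not isolated)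
Conditions: (R)-2-methyl-CBS-oxazaborolidine (10 mol %), BH3·SMe2, THF, −20 °C; MeOH quench; then PPTS (cat.), MeOH, rt
Reagents that add atoms: none
Why: Corey–Bakshi–Shibata reduction, in which the ketone binds the (R)-oxazaborolidine–borane complex with the α-branched alkene arm as the large group and the ring CH2 as the small one, so hydride arrives on the α face and sets C7 as S (O7 β); the labile primary TES ether then falls off by acid-catalysed methanolysis in the same flask.

Step 4
Reactants: 6 (1S)-2-(hydroxymethyl)cyclopent-2-en-1-ol
Product: 7 (7aS)-2,2-di-tert-butyl-4,6,7,7a-tetrahydrocyclopenta[d][1,3,2]dioxasiline (7,10-O-silylene; C8=C9 alkene)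
Conditions: tBu2Si(OTf)2, 2,6-lutidine, CH2Cl2, 0 °C
Reagents that add atoms: di-tert-butylsilyl bis(trifluoromethanesulfonate), CC(C)(C)[Si](OS(=O)(=O)C(F)(F)F)(OS(=O)(=O)C(F)(F)F)C(C)(C)C
Why: Standard cyclic silylene protection of a 1,3-diol, giving a six-membered dioxasilinane that ties O7 and C10 together on the β side of the carbocycle and places two tert-butyl groups over that face.

Step 5
Reactants: 7 silylene-protected cyclopentene (C8=C9)
Product: 8 8α,9α-epoxide of 7
Conditions: mCPBA, CH2Cl2, 0 °C
Reagents that add atoms: 3-chloroperbenzoic acid (mCPBA), OOC(=O)c1cccc(Cl)c1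
Why: Prilezhaev epoxidation of the trisubstituted alkene, where no free hydroxyl can direct the peracid, so it approaches anti to O7 and the silylene ring, and this sets C8 with oxygen α and C10 β (C9 is only a temporary centre).

Step 6
Reactants: 8 8α,9α-epoxide
Product: 11 (4aR,7aS)-2,2-di-tert-butyl-7,7a-dihydro-4H-cyclopenta[d][1,3,2]dioxasilin-4a-ol (8α-OH; C5=C9 alkene; 7,10-O-silylene), via hydroxy selenide 9 (not isolated), via selenoxide 10 (not isolated)
Conditions: PhSeSePh, NaBH4, EtOH, rt to 50 °C; then THF, 30% H2O2, 0 °C to rt
Reagents that add atoms: none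
Why: Organoselenium epoxide-to-allylic-alcohol transposition, in which the soft selenolate opens the epoxide by SN2 at the secondary C9 and leaves the C8–O bond and its configuration untouched; the derived selenoxide then undergoes syn elimination toward C5, the only neighbour that carries hydrogen.

Step 7
Reactants: 11 silylene-protected cyclopentenol (C5=C9); 12 triformylmethane
Product: 15 4-formyl iridoid lactol (1β-OH; 8α-OH; 7β,10-O-di-tert-butylsilylene; H5β; H9β), via cyclobutanol photoadduct 13 (not isolated), via open tricarbonyl enol 14 (not isolated)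
Conditions: 12 (3 equiv, in portions), hν (medium-pressure Hg lamp, Pyrex filter), degassed CH2Cl2, 0 °C; run to partial conversion, 11 recovered
Reagents that add atoms: none
Why: Light excites the chelated enol of 12 (hydroxymethylene-malonaldehyde), whose C1=C4 bond adds across C5=C9 in a [2+2] photocycloaddition to cyclobutanol 13 (new bonds C4–C5 and C1–C9); 13 is a β-hydroxy aldehyde and opens by retro-aldol cleavage of C1–C4 to 14, whose enol oxygen adds to the freed C1 aldehyde (new bond C1–O2). The closest known reaction type is the de Mayo reaction of enolised formyl compounds with cyclopentenes, the classical photochemical entry to iridoid aglycones. The only ring that is kept, the dihydropyran, closes by 6-exo-trig hemiacetalisation, while the four-membered ring is transient. C5 and C9 must come out cis because both bonds form on one face of a five-membered ring alkene, and that face is α because the tBu2Si-bridged O7/C10 ring covers the β face and the α-oriented 8-OH can hydrogen-bond to a formyl oxygen of the incoming enol; C1 is under thermodynamic control and settles with OH on the convex β face, pseudo-axial and trans to the C9–C8 bond. The step needs orientational selectivity, which sterics should secure: the fully substituted enol carbon C4 with its two formyl groups bonds to C5 beside the C6 methylene, and the slim CH(OH) terminus C1 takes C9 beside the quaternary C8. The three formyl groups of 12 are equivalent, so every enol tautomer leads to the same product and the spare one arrives as C11 at the aldehyde level, while Pyrex filtering and portionwise addition of 12 limit secondary photolysis of the enal.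

Step 8
Reactants: 15 4-formyl iridoid lactol; 16 (S)-3-methylpentanoic acid
Product: 17 1β-O-[(3S)-3-methylpentanoyl] 4-formyl iridoid with 7,10-O-silylene
Conditions: 16 (1.3 equiv), DIC, DMAP (0.2 equiv), CH2Cl2, −10 °C to rt
Reagents that add atoms: none
Why: Steglich esterification of a lactol whose anomers interconvert through 14, so the β-hydroxyl on the convex face (trans to the C9–C8 bond, favoured by the anomeric effect) should be the one acylated, fixing C1 as S; the tertiary 8-OH is too hindered to compete and the β-stereocentre of the acid cannot epimerise.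

Step 9
Reactants: 17 1-O-acyl silylene aldehyde
Product: 18 7β,8α,10-triol 1-O-acyl 4-formyl iridoid
Conditions: HF·pyridine, pyridine, THF, 0 °C
Reagents that add atoms: none
Why: Fluoride cleavage of the silylene driven by Si–F bond formation, done while the C4 formyl group still draws electron density from O2, so the acyloxy acetal at C1 should not ionise in the buffered medium.

Step 10
Reactants: 19 (E)-4-hydroxycinnamic acid (p-coumaric acid)
Product: 21 (E)-4-(tert-butyldimethylsilyloxy)cinnamic acid, via bis-TBS coumarate 20 (not isolated)
Conditions: TBSCl (2.2 equiv), imidazole, DMF, rt; then AcOH/THF/H2O, rt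
Reagents that add atoms: tert-butyldimethylsilyl chloride (TBSCl), CC(C)(C)[Si](C)(C)Cl
Why: Exhaustive silylation followed by selective hydrolysis of the far more labile silyl ester, the usual route to phenol-protected hydroxycinnamic acids, which leaves the E-alkene untouched.

Step 11
Reactants: 18 triol aldehyde; 21 (E)-4-(tert-butyldimethylsilyloxy)cinnamic acid
Product: 22 10-O-[(E)-4-(tert-butyldimethylsilyloxy)cinnamoyl] 1-O-acyl 4-formyl iridoid (7β-OH and 8α-OH free)
Conditions: 21 (1.05 equiv), DIC, DMAP (0.1 equiv), CH2Cl2, −20 to 0 °C
Reagents that add atoms: none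
Why: Steglich esterification under kinetic control, where the primary 10-OH should outrun the secondary 7-OH and the tertiary 8-OH is inert; because C11 is still an aldehyde, no second primary alcohol competes.

Step 12
Reactants: 22 10-O-coumaroyl aldehyde
Product: 23 11-hydroxy compound (phenol still TBS-protected)
Conditions: NaBH4, CeCl3·7H2O, MeOH/THF, −40 °C; pH 7 buffer
Reagents that add atoms: none
Why: Luche reduction, in which the hard cerium-modified borohydride attacks the aldehyde carbonyl in 1,2 fashion and leaves the C3=C4 enol ether, the cinnamate double bond and both esters alone; low temperature and a neutral quench protect the acetal, which becomes more labile once the aldehyde is gone.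

Step 13
Reactants: 23 TBS-protected precursor
Product: 24 target CNP0241834.1
Conditions: TBAF/AcOH (1:1), THF, 0 °C
Reagents that add atoms: none
Why: Fluoride cleavage of an aryl silyl ether, fast at 0 °C because phenoxide is a good leaving group, with acetic acid holding the medium near neutral so that no acyl migration or ester cleavage should occur.

**Compound list**
1 | cyclopent-2-en-1-one | O=C1C=CCC1 | starting material
2 | formaldehyde | C=O | starting material
3 | 2-(hydroxymethyl)cyclopent-2-en-1-one | O=C1CCC=C1CO | intermediate
4 | 2-[(triethylsilyloxy)methyl]cyclopent-2-en-1-one | O=C1CCC=C1CO[Si](CC)(CC)CC | intermediate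
5 | (1S)-2-[(triethylsilyloxy)methyl]cyclopent-2-en-1-ol (not isolated) | CC[Si](CC)(CC)OCC1=CCC[C@@H]1O | intermediate
6 | (1S)-2-(hydroxymethyl)cyclopent-2-en-1-ol | OCC1=CCC[C@@H]1O | intermediate
7 | (7aS)-2,2-di-tert-butyl-4,6,7,7a-tetrahydrocyclopenta[d][1,3,2]dioxasiline | C1=C2CO[Si](C(C)(C)C)(C(C)(C)C)O[C@H]2CC1 | intermediate
8 | 8α,9α-epoxide of 7 (O7 and C10 β) | C1C[C@@H]2O[Si](C(C)(C)C)(C(C)(C)C)OC[C@@]23O[C@@H]13 | intermediate
9 | 8α-hydroxy-9β-phenylselanyl silylene (not isolated) | O[C@]12CO[Si](C(C)(C)C)(C(C)(C)C)O[C@H]1CC[C@H]2[Se]c1ccccc1 | intermediate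
10 | selenoxide of 9, both configurations at Se (not isolated) | O[C@]12CO[Si](C(C)(C)C)(C(C)(C)C)O[C@H]1CC[C@H]2[Se](=O)c1ccccc1 | intermediate
11 | (4aR,7aS)-2,2-di-tert-butyl-7,7a-dihydro-4H-cyclopenta[d][1,3,2]dioxasilin-4a-ol (7S,8R in iridoid numbering) | C1=C[C@@]2(O)CO[Si](C(C)(C)C)(C(C)(C)C)O[C@H]2C1 | intermediate
12 | triformylmethane | O=CC(C=O)C=O | starting material
13 | cyclobutanol photoadduct, C5–C4(CHO)2–C1H(OH)–C9 ring on the α face, C1 epimers (not isolated) | O=CC1(C=O)C(O)[C@H]2[C@@H]1C[C@@H]3O[Si](C(C)(C)C)(C(C)(C)C)OC[C@]23O | intermediate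
14 | open tricarbonyl enol, C9–CHO and C5–C(CHO)=CHOH (not isolated) | O=C[C@H]1[C@@H](C(C=O)=CO)C[C@@H]2O[Si](C(C)(C)C)(C(C)(C)C)OC[C@]12O | intermediate
15 | 4-formyl iridoid lactol, 1β-OH, 8α-OH, 7β,10-O-di-tert-butylsilylene, H5β, H9β | O[C@@H]1OC=C(C=O)[C@H]2C[C@@H]3O[Si](C(C)(C)C)(C(C)(C)C)OC[C@]3(O)[C@@H]12 | intermediate
16 | (S)-3-methylpentanoic acid | CC[C@H](C)CC(=O)O | starting material
17 | 1β-O-[(3S)-3-methylpentanoyl] derivative of 15 | CC[C@H](C)CC(=O)O[C@@H]1OC=C(C=O)[C@H]2C[C@@H]3O[Si](C(C)(C)C)(C(C)(C)C)OC[C@]3(O)[C@@H]12 | intermediate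
18 | 7β,8α,10-triol 1-O-acyl 4-formyl iridoid | CC[C@H](C)CC(=O)O[C@@H]1OC=C(C=O)[C@H]2C[C@H](O)[C@](O)(CO)[C@@H]12 | intermediate
19 | (E)-4-hydroxycinnamic acid | OC(=O)/C=C/c1ccc(O)cc1 | starting material
20 | tert-butyldimethylsilyl (E)-4-(tert-butyldimethylsilyloxy)cinnamate (not isolated) | CC(C)(C)[Si](C)(C)OC(=O)/C=C/c1ccc(O[Si](C)(C)C(C)(C)C)cc1 | intermediate
21 | (E)-4-(tert-butyldimethylsilyloxy)cinnamic acid | OC(=O)/C=C/c1ccc(O[Si](C)(C)C(C)(C)C)cc1 | intermediate
22 | 10-O-[(E)-4-(TBSO)cinnamoyl] 1-O-acyl 4-formyl iridoid | CC[C@H](C)CC(=O)O[C@@H]1OC=C(C=O)[C@H]2C[C@H](O)[C@](O)(COC(=O)/C=C/c3ccc(O[Si](C)(C)C(C)(C)C)cc3)[C@@H]12 | intermediate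
23 | 11-hydroxy analogue of 22 | CC[C@H](C)CC(=O)O[C@@H]1OC=C(CO)[C@H]2C[C@H](O)[C@](O)(COC(=O)/C=C/c3ccc(O[Si](C)(C)C(C)(C)C)cc3)[C@@H]12 | intermediate
24 | (1S,4aS,6S,7R,7aS)-6,7-dihydroxy-4-(hydroxymethyl)-7-{[(E)-3-(4-hydroxyphenyl)prop-2-enoyl]oxymethyl}-1,4a,5,6,7,7a-hexahydrocyclopenta[c]pyran-1-yl (3S)-3-methylpentanoate | CC[C@H](C)CC(=O)O[C@@H]1OC=C(CO)[C@H]2C[C@H](O)[C@](O)(COC(=O)/C=C/c3ccc(O)cc3)[C@@H]12 | target

Total step count: 13. Longest linear sequence: 12 steps (steps 1–9 and 11–13; step 10 is a one-step side branch).

**Steps most likely to fail**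

Step 7. The enol may add with the reverse orientation or partly from the β face. Slow bimolecular capture may also let the enal product be consumed by further photoreaction. The fallback makes the cycloaddition intramolecular through a temporary silicon tether.
- It sets out from 11. Excess Me2SiCl2, Et3N and DMAP in CH2Cl2 should give the chlorodimethylsilyl ether F1.
- After the volatile dichlorosilane is stripped off, the triethylammonium enolate of 12 is added to give the mixed silyl enol ether F2, which is irradiated without purification.
- The four-atom link C8–O–Si–O lets C1 reach only C9, and only from the α face on which O8 stands. The silicon-bridged cyclobutane F3 should therefore form with orientation and face fixed by the six-membered dioxasilinane that closes with it.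
- Mild hydrolysis (AcOH/THF/H2O) takes off the dimethylsilyl bridge but not the di-tert-butylsilylene. This releases cyclobutanol 13, which fragments and closes as before, so the route is rejoined at 15.

Step 11. Acylation may spread to O7, or the coumaroyl group may drift between O10 and the cis-disposed O7 under the basic catalyst. The fallback differentiates the two oxygens by protection instead of by rate.
- It sets out from 17. BF3·SMe2 in CH2Cl2 at 0 °C opens the silylene at its less hindered oxygen and should give the 7-O-(di-tert-butylfluorosilyl) 10-alcohol F4.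
- In F4 the 10-OH is the only acylable hydroxyl. Steglich coupling with 21 gives the coumarate F5, and Luche reduction gives the 11-alcohol F6.
- One treatment with pyridine-buffered HF·pyridine removes the fluorosilyl ether and the phenolic TBS group together. The route is rejoined at 24.

Step 6. The SN2 opening may be sluggish, because the selenolate must come in from the shielded β face beside the quaternary C8. Prolonged heating in basic ethanol may also erode the silylene. The fallback bypasses both the epoxide and selenium.
- It sets out from 7. A Schenck ene reaction with singlet oxygen (O2, tetraphenylporphyrin, visible light, CH2Cl2, −20 °C) should attack the open α face.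
- Oxygen bonds to C8 and the α-hydrogen at C5 is abstracted. The hydrogens on the oxygen-bearing C7 and C10 are deactivated and held in the silylene ring. The product is the tertiary allylic hydroperoxide F7.
- Reduction with PPh3 in the same flask rejoins the route at 11.

**Further compounds**
F1 | step 7 | chlorodimethylsilyl ether of 11 at O8 | C1=C[C@@]2(O[Si](C)(C)Cl)CO[Si](C(C)(C)C)(C(C)(C)C)O[C@H]2C1
F2 | step 7 | mixed silyl enol ether, 8-O–SiMe2–O–CH=C(CHO)2 | C1=C[C@@]2(O[Si](C)(C)OC=C(C=O)C=O)CO[Si](C(C)(C)C)(C(C)(C)C)O[C@H]2C1
F3 | step 7 | silicon-bridged cyclobutane, O1 and O8 joined by SiMe2, cyclobutane on the α face | O=CC1(C=O)[C@H]2C[C@@H]3O[Si](C(C)(C)C)(C(C)(C)C)OC[C@@]34O[Si](C)(C)O[C@@H]1[C@@H]24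
F4 | step 11 | 7-O-(di-tert-butylfluorosilyl) 10-alcohol from 17 | CC[C@H](C)CC(=O)O[C@@H]1OC=C(C=O)[C@H]2C[C@H](O[Si](F)(C(C)(C)C)C(C)(C)C)[C@](O)(CO)[C@@H]12
F5 | step 11 | 10-O-[(E)-4-(TBSO)cinnamoyl] derivative of F4 | CC[C@H](C)CC(=O)O[C@@H]1OC=C(C=O)[C@H]2C[C@H](O[Si](F)(C(C)(C)C)C(C)(C)C)[C@](O)(COC(=O)/C=C/c3ccc(O[Si](C)(C)C(C)(C)C)cc3)[C@@H]12
F6 | step 11 | 11-alcohol from F5 | CC[C@H](C)CC(=O)O[C@@H]1OC=C(CO)[C@H]2C[C@H](O[Si](F)(C(C)(C)C)C(C)(C)C)[C@](O)(COC(=O)/C=C/c3ccc(O[Si](C)(C)C(C)(C)C)cc3)[C@@H]12
F7 | step 6 | 8α-hydroperoxide with C5=C9 alkene and 7,10-O-silylene | C1=C[C@@]2(OO)CO[Si](C(C)(C)C)(C(C)(C)C)O[C@H]2C1
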